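The bond to cut is O1–C2 of the dihydrofuran ring B. C2 is benzylic to the 4-hydroxy-3,5-dimethoxyphenyl ring C, so two-electron oxidation of that phenol turns C2 into the exocyclic carbon of a para-quinone methide. The ring A phenol oxygen O1, held four bonds away through C7a, C3a and C3, then adds to it. In one operation ring B closes and C2 is set trans to C3, whose configuration comes from an earlier oxazolidinone-directed benzylation. The precursor is an open-chain (R)-2,3-diarylpropan-1-ol with both phenols free, the C5 aldehyde in place to deactivate the ring A phenol, and the hydroxymethyl group unprotected.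

Key step: step 14

Remarks on the chemistry:
- Ring A is the benzo ring, ring B the dihydrofuran and ring C the 4-hydroxy-3,5-dimethoxyphenyl group; atom numbers are those of the 2,3-dihydrobenzofuran.
- A free C5 aldehyde would not survive enolate formation, LiBH4 or hydrogenolysis, so it travels as a 5,5-dimethyl-1,3-dioxane from step 4 to step 13.
- No silyl ether is placed on the C3 hydroxymethyl group. That oxygen could reach C2 only through a four-membered ring, and Ag2O leaves a primary alcohol alone, so a silylation and a desilylation are saved.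

Step 1
Reactants: 1 vanillin; 2 allyl bromide
Product: 3 4-(allyloxy)-3-methoxybenzaldehyde
Conditions: K2CO3, acetone, reflux
Reagents that add atoms: none
Why: Williamson ether synthesis, in which the phenoxide of vanillin (the only nucleophilic site) displaces bromide from the allylic halide by SN2.

Step 2
Reactants: 3 4-(allyloxy)-3-methoxybenzaldehyde
Product: 5 3-allyl-4-hydroxy-5-methoxybenzaldehyde, via ortho-dienone 4 (not isolated)
Conditions: N-methyl-2-pyrrolidone, 200 °C, N2
Reagents that add atoms: none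
Why: Aromatic Claisen rearrangement, whose [3,3] shift can deliver the allyl group only to the free ortho carbon because the other ortho position carries the methoxy group, after which dienone 4 tautomerises to the phenol.

Step 3
Reactants: 5 3-allyl-4-hydroxy-5-methoxybenzaldehyde
Product: 6 3-allyl-4-(benzyloxy)-5-methoxybenzaldehyde
Conditions: BnBr, K2CO3, DMF, 60 °C
Reagents that add atoms: benzyl bromide BrCc1ccccc1
Why: Williamson ether synthesis that installs a benzyl ether, which should withstand osmylation, chlorite, the sodium enolate and LiBH4 and leave later by hydrogenolysis together with the benzyl group of ring C.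

Step 4
Reactants: 6 3-allyl-4-(benzyloxy)-5-methoxybenzaldehyde
Product: 7 2-[3-allyl-4-(benzyloxy)-5-methoxyphenyl]-5,5-dimethyl-1,3-dioxane
Conditions: 2,2-dimethylpropane-1,3-diol, TsOH·H2O (cat.), toluene, reflux, Dean–Stark
Reagents that add atoms: 2,2-dimethylpropane-1,3-diol OCC(C)(C)CO
Why: Acid-catalysed acetalisation driven by azeotropic removal of water masks the aldehyde against chlorite, the enolate and hydride, the six-membered gem-dimethyl acetal being chosen for its better resistance to the weakly acidic chlorite buffer of step 6.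

Step 5
Reactants: 7 2-[3-allyl-4-(benzyloxy)-5-methoxyphenyl]-5,5-dimethyl-1,3-dioxane
Product: 9 2-[2-(benzyloxy)-5-(5,5-dimethyl-1,3-dioxan-2-yl)-3-methoxyphenyl]acetaldehyde, via vicinal diol 8 (not isolated)
Conditions: OsO4 (cat.), NaIO4, 2,6-lutidine, dioxane/H2O 3:1, rt; crude aldehyde used at once
Reagents that add atoms: osmium tetroxide O=[Os](=O)(=O)=O (oxygen donor, restored by sodium periodate [Na+].[O-]I(=O)(=O)=O)
Why: Lemieux–Johnson oxidation, in which catalytic osmylation of the monosubstituted alkene gives diol 8 and periodate cleaves it in the same flask, 2,6-lutidine keeping the medium near neutral so that the acetal and the enolisable arylacetaldehyde should survive.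

Step 6
Reactants: 9 2-[2-(benzyloxy)-5-(5,5-dimethyl-1,3-dioxan-2-yl)-3-methoxyphenyl]acetaldehyde
Product: 10 2-[2-(benzyloxy)-5-(5,5-dimethyl-1,3-dioxan-2-yl)-3-methoxyphenyl]acetic acid
Conditions: NaClO2, NaH2PO4, 2-methyl-2-butene, t-BuOH/H2O, 0 °C to rt
Reagents that add atoms: sodium chlorite [Na+].[O-]Cl=O
Why: Pinnick oxidation converts the aldehyde to the acid without enolisation, while 2-methyl-2-butene removes the hypochlorous acid that could otherwise chlorinate the electron-rich ring.

Step 7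
Reactants: 10 2-[2-(benzyloxy)-5-(5,5-dimethyl-1,3-dioxan-2-yl)-3-methoxyphenyl]acetic acid
Product: 12 (4R)-4-benzyl-3-{2-[2-(benzyloxy)-5-(5,5-dimethyl-1,3-dioxan-2-yl)-3-methoxyphenyl]acetyl}-1,3-oxazolidin-2-one, via mixed pivalic anhydride 11 (not isolated)
Conditions: t-BuCOCl, Et3N, THF, −20 °C; then LiCl, (R)-4-benzyl-1,3-oxazolidin-2-one, rt
Reagents that add atoms: (R)-4-benzyl-1,3-oxazolidin-2-one O=C1N[C@H](Cc2ccccc2)CO1
Why: N-acylation of the oxazolidinone through the mixed anhydride, with LiCl and Et3N activating the carbamate N–H, avoids both a strong base and an acid chloride that would form a ketene from the arylacetic acid, and the hindered pivaloyl carbonyl directs attack to the arylacetyl side.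

Step 8
Reactants: 13 syringaldehyde
Product: 14 4-(benzyloxy)-3,5-dimethoxybenzaldehyde
Conditions: BnBr, K2CO3, DMF, 60 °C
Reagents that add atoms: benzyl bromide BrCc1ccccc1
Why: Williamson ether synthesis on the acidic, para-formyl-substituted phenol protects the future ring C hydroxyl with the same group as ring A.

Step 9
Reactants: 14 4-(benzyloxy)-3,5-dimethoxybenzaldehyde
Product: 15 [4-(benzyloxy)-3,5-dimethoxyphenyl]methanol
Conditions: NaBH4, MeOH, 0 °C
Reagents that add atoms: none
Why: Borohydride reduction of an aromatic aldehyde to the benzylic alcohol, with no other reducible group present.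

Step 10
Reactants: 15 [4-(benzyloxy)-3,5-dimethoxyphenyl]methanol
Product: 16 2-(benzyloxy)-5-(bromomethyl)-1,3-dimethoxybenzene
Conditions: PBr3, Et2O, 0 °C; used freshly prepared
Reagents that add atoms: phosphorus tribromide BrP(Br)Br
Why: Conversion of an activated benzylic alcohol to the bromide through its phosphite ester and bromide displacement, a standard reaction that tolerates aryl ethers.

Step 11
Reactants: 12 (4R)-4-benzyl-3-{2-[2-(benzyloxy)-5-(5,5-dimethyl-1,3-dioxan-2-yl)-3-methoxyphenyl]acetyl}-1,3-oxazolidin-2-one; 16 2-(benzyloxy)-5-(bromomethyl)-1,3-dimethoxybenzene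
Product: 18 (4R)-4-benzyl-3-[(2R)-2-[2-(benzyloxy)-5-(5,5-dimethyl-1,3-dioxan-2-yl)-3-methoxyphenyl]-3-[4-(benzyloxy)-3,5-dimethoxyphenyl]propanoyl]-1,3-oxazolidin-2-one, via sodium Z-enolate 17 (not isolated)
Conditions: NaN(SiMe3)2, THF, −78 °C; then 16, −78 to −40 °C
Reagents that add atoms: none
Why: Evans alkylation, in which the chelated Z-enolate 17 is shielded on one face by the benzyl group of the (R)-auxiliary so that the benzylic bromide adds from the other face and sets the future C3 with the R configuration, a reaction type well established for arylacetyl imides and benzylic bromides.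

Step 12
Reactants: 18 (4R)-4-benzyl-3-[(2R)-2-[2-(benzyloxy)-5-(5,5-dimethyl-1,3-dioxan-2-yl)-3-methoxyphenyl]-3-[4-(benzyloxy)-3,5-dimethoxyphenyl]propanoyl]-1,3-oxazolidin-2-one
Product: 19 (2R)-2-[2-(benzyloxy)-5-(5,5-dimethyl-1,3-dioxan-2-yl)-3-methoxyphenyl]-3-[4-(benzyloxy)-3,5-dimethoxyphenyl]propan-1-ol
Conditions: LiBH4, H2O (1 equiv), THF, 0 °C
Reagents that add atoms: none
Why: Reductive cleavage of the imide by LiBH4 at the exocyclic carbonyl, where the aldehyde formed is reduced at once so that the α-aryl stereocentre should not epimerise, and the acetal and benzyl ethers are inert.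

Step 13
Reactants: 19 (2R)-2-[2-(benzyloxy)-5-(5,5-dimethyl-1,3-dioxan-2-yl)-3-methoxyphenyl]-3-[4-(benzyloxy)-3,5-dimethoxyphenyl]propan-1-ol
Product: 21 4-hydroxy-3-[(2R)-1-hydroxy-3-(4-hydroxy-3,5-dimethoxyphenyl)propan-2-yl]-5-methoxybenzaldehyde, via debenzylated acetal 20 (not isolated)
Conditions: H2 (1 atm), Pd/C, NaHCO3, EtOAc/EtOH, rt; filter; then 1 M HCl, THF, 40 °C
Reagents that add atoms: water O
Why: Hydrogenolysis of the two aryl benzyl ethers over Pd/C in a medium kept free of acid should leave the acetal in 20, and dilute acid then hydrolyses that acetal, which the newly freed para-hydroxyl makes very labile.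

Step 14
Reactants: 21 4-hydroxy-3-[(2R)-1-hydroxy-3-(4-hydroxy-3,5-dimethoxyphenyl)propan-2-yl]-5-methoxybenzaldehyde
Product: 23 (2S,3R)-2-(4-hydroxy-3,5-dimethoxyphenyl)-3-(hydroxymethyl)-7-methoxy-2,3-dihydro-1-benzofuran-5-carbaldehyde, via para-quinone methide 22 (not isolated)
Conditions: Ag2O (1.1 equiv), CH2Cl2/acetone, rt, dark, argon
Reagents that add atoms: none
Why: Ag2O (monovalent silver) removes two electrons and two protons from the 4-alkyl-2,6-dimethoxyphenol by way of a phenoxyl radical whose ortho positions are blocked by methoxy groups, so it should be channelled to quinone methide 22, in which C2 is electrophilic without any leaving group. The ring A phenol oxygen then adds to C2 in a 1,6-conjugate addition that rearomatises ring C and closes ring B in a 5-exo-trig mode, the attacked C2=C double bond lying outside the new ring. The closest known reactions are the Ag2O or DDQ oxidation of 4-alkyl-2,6-dimethoxyphenols to para-quinone methides and the phenol-to-quinone-methide closure that forms phenylcoumarans in oxidative coupling of 4-propenylphenols. The C2 configuration is controlled by the existing C3 stereocentre, because the ring C aryl group and the hydroxymethyl group avoid each other in the envelope transition state, and a cis isomer could reopen to 22 and close again, so the trans (2S,3R) product should prevail. The step needs oxidation of the ring C phenol only, which the C5 formyl group secures by making the ring A phenol electron-poor and hard to oxidise, while the primary alcohol cannot reach C2 through a reasonable ring size. Only a slight excess of oxidant is used because the product still carries the oxidisable ring C phenol.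

Step 15
Reactants: 23 (2S,3R)-2-(4-hydroxy-3,5-dimethoxyphenyl)-3-(hydroxymethyl)-7-methoxy-2,3-dihydro-1-benzofuran-5-carbaldehyde; 24 malonic acid
Product: 26 (2E)-3-[(2S,3R)-2-(4-hydroxy-3,5-dimethoxyphenyl)-3-(hydroxymethyl)-7-methoxy-2,3-dihydro-1-benzofuran-5-yl]prop-2-enoic acid, via arylidenemalonic acid 25 (not isolated)
Conditions: pyridine, piperidine (cat.), 70 °C; dilute HCl work-up
Reagents that add atoms: none
Why: Knoevenagel–Doebner condensation, in which amine-catalysed condensation gives 25 and decarboxylation in pyridine delivers the E-acrylic acid, the excess malonic acid keeping the phenol protonated so that ring B, C2 and C3 should stay untouched.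

Compound list
1 | vanillin (4-hydroxy-3-methoxybenzaldehyde) | COc1cc(C=O)ccc1O | starting material
2 | allyl bromide (3-bromoprop-1-ene) | C=CCBr | starting material
3 | 4-(allyloxy)-3-methoxybenzaldehyde | C=CCOc1ccc(C=O)cc1OC | intermediate
4 | 6-allyl-4-formyl-2-methoxycyclohexa-2,4-dien-1-one (ortho-dienone, racemic, not isolated) | C=CCC1C=C(C=O)C=C(OC)C1=O | intermediate
5 | 3-allyl-4-hydroxy-5-methoxybenzaldehyde | C=CCc1cc(C=O)cc(OC)c1O | intermediate
6 | 3-allyl-4-(benzyloxy)-5-methoxybenzaldehyde | C=CCc1cc(C=O)cc(OC)c1OCc1ccccc1 | intermediate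
7 | 2-[3-allyl-4-(benzyloxy)-5-methoxyphenyl]-5,5-dimethyl-1,3-dioxane | C=CCc1cc(C2OCC(C)(C)CO2)cc(OC)c1OCc1ccccc1 | intermediate
8 | 3-[2-(benzyloxy)-5-(5,5-dimethyl-1,3-dioxan-2-yl)-3-methoxyphenyl]propane-1,2-diol (racemic, not isolated) | OCC(O)Cc1cc(C2OCC(C)(C)CO2)cc(OC)c1OCc1ccccc1 | intermediate
9 | 2-[2-(benzyloxy)-5-(5,5-dimethyl-1,3-dioxan-2-yl)-3-methoxyphenyl]acetaldehyde | O=CCc1cc(C2OCC(C)(C)CO2)cc(OC)c1OCc1ccccc1 | intermediate
10 | 2-[2-(benzyloxy)-5-(5,5-dimethyl-1,3-dioxan-2-yl)-3-methoxyphenyl]acetic acid | OC(=O)Cc1cc(C2OCC(C)(C)CO2)cc(OC)c1OCc1ccccc1 | intermediate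
11 | 2-[2-(benzyloxy)-5-(5,5-dimethyl-1,3-dioxan-2-yl)-3-methoxyphenyl]acetic 2,2-dimethylpropanoic anhydride (not isolated) | CC(C)(C)C(=O)OC(=O)Cc1cc(C2OCC(C)(C)CO2)cc(OC)c1OCc1ccccc1 | intermediate
12 | (4R)-4-benzyl-3-{2-[2-(benzyloxy)-5-(5,5-dimethyl-1,3-dioxan-2-yl)-3-methoxyphenyl]acetyl}-1,3-oxazolidin-2-one | O=C(Cc1cc(C2OCC(C)(C)CO2)cc(OC)c1OCc1ccccc1)N1[C@H](Cc2ccccc2)COC1=O | intermediate
13 | syringaldehyde (4-hydroxy-3,5-dimethoxybenzaldehyde) | COc1cc(C=O)cc(OC)c1O | starting material
14 | 4-(benzyloxy)-3,5-dimethoxybenzaldehyde | COc1cc(C=O)cc(OC)c1OCc1ccccc1 | intermediate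
15 | [4-(benzyloxy)-3,5-dimethoxyphenyl]methanol | COc1cc(CO)cc(OC)c1OCc1ccccc1 | intermediate
16 | 2-(benzyloxy)-5-(bromomethyl)-1,3-dimethoxybenzene | COc1cc(CBr)cc(OC)c1OCc1ccccc1 | intermediate
17 | sodium (Z)-1-[(4R)-4-benzyl-2-oxo-1,3-oxazolidin-3-yl]-2-[2-(benzyloxy)-5-(5,5-dimethyl-1,3-dioxan-2-yl)-3-methoxyphenyl]ethen-1-olate (not isolated) | [Na+].[O-]/C(=C\c1cc(C2OCC(C)(C)CO2)cc(OC)c1OCc1ccccc1)N1[C@H](Cc2ccccc2)COC1=O | intermediate
18 | (4R)-4-benzyl-3-[(2R)-2-[2-(benzyloxy)-5-(5,5-dimethyl-1,3-dioxan-2-yl)-3-methoxyphenyl]-3-[4-(benzyloxy)-3,5-dimethoxyphenyl]propanoyl]-1,3-oxazolidin-2-one | O=C([C@H](Cc1cc(OC)c(OCc2ccccc2)c(OC)c1)c1cc(C2OCC(C)(C)CO2)cc(OC)c1OCc1ccccc1)N1[C@H](Cc2ccccc2)COC1=O | intermediate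
19 | (2R)-2-[2-(benzyloxy)-5-(5,5-dimethyl-1,3-dioxan-2-yl)-3-methoxyphenyl]-3-[4-(benzyloxy)-3,5-dimethoxyphenyl]propan-1-ol | OC[C@H](Cc1cc(OC)c(OCc2ccccc2)c(OC)c1)c1cc(C2OCC(C)(C)CO2)cc(OC)c1OCc1ccccc1 | intermediate
20 | (2R)-2-[5-(5,5-dimethyl-1,3-dioxan-2-yl)-2-hydroxy-3-methoxyphenyl]-3-(4-hydroxy-3,5-dimethoxyphenyl)propan-1-ol (not isolated) | OC[C@H](Cc1cc(OC)c(O)c(OC)c1)c1cc(C2OCC(C)(C)CO2)cc(OC)c1O | intermediate
21 | 4-hydroxy-3-[(2R)-1-hydroxy-3-(4-hydroxy-3,5-dimethoxyphenyl)propan-2-yl]-5-methoxybenzaldehyde | OC[C@H](Cc1cc(OC)c(O)c(OC)c1)c1cc(C=O)cc(OC)c1O | intermediate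
22 | 4-hydroxy-3-[(2R)-1-hydroxy-3-(3,5-dimethoxy-4-oxocyclohexa-2,5-dien-1-ylidene)propan-2-yl]-5-methoxybenzaldehyde (para-quinone methide, not isolated) | OC[C@H](C=C1C=C(OC)C(=O)C(OC)=C1)c1cc(C=O)cc(OC)c1O | intermediate
23 | (2S,3R)-2-(4-hydroxy-3,5-dimethoxyphenyl)-3-(hydroxymethyl)-7-methoxy-2,3-dihydro-1-benzofuran-5-carbaldehyde (2,3-trans) | COc1cc([C@H]2Oc3c(OC)cc(C=O)cc3[C@@H]2CO)cc(OC)c1O | intermediate
24 | malonic acid | OC(=O)CC(=O)O | starting material
25 | 2-{[(2S,3R)-2-(4-hydroxy-3,5-dimethoxyphenyl)-3-(hydroxymethyl)-7-methoxy-2,3-dihydro-1-benzofuran-5-yl]methylidene}propanedioic acid (not isolated) | COc1cc([C@H]2Oc3c(OC)cc(C=C(C(=O)O)C(=O)O)cc3[C@@H]2CO)cc(OC)c1O | intermediate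
26 | (2E)-3-[(2S,3R)-2-(4-hydroxy-3,5-dimethoxyphenyl)-3-(hydroxymethyl)-7-methoxy-2,3-dihydro-1-benzofuran-5-yl]prop-2-enoic acid | COc1cc([C@H]2Oc3c(OC)cc(/C=C/C(=O)O)cc3[C@@H]2CO)cc(OC)c1O | target

Total step count: 15. Longest linear sequence: 12 steps from vanillin (steps 1–7 and 11–15). The bromide arm from syringaldehyde (steps 8–10) adds three steps.

Steps most likely to fail

Step 14 (highest risk). The quinone methide may lose the C3 hydrogen and tautomerise to a stilbene before O1 adds. The phenoxyl radicals may couple between molecules, or the product may be oxidised again at C2 and aromatise. The fallback introduces the C2 oxygen by an aldol reaction and closes ring B with acid instead of an oxidant. It sets out from acid 10 (with aldehyde 14 as partner) and comes back at 23.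
- Acid 10 would be attached to the enantiomeric auxiliary under the conditions of step 7 to give (4S)-4-benzyl-3-{2-[2-(benzyloxy)-5-(5,5-dimethyl-1,3-dioxan-2-yl)-3-methoxyphenyl]acetyl}-1,3-oxazolidin-2-one F1.
- Its dibutylboron Z-enolate (Bu2BOTf, i-Pr2NEt, CH2Cl2, −78 to 0 °C) should add to 14 in an Evans syn aldol reaction. The open boron enolate reacts from the face opposite to that used by the chelated sodium enolate, so the (S)-auxiliary gives the same C3 configuration. The adduct is (4S)-4-benzyl-3-[(2S,3S)-2-[2-(benzyloxy)-5-(5,5-dimethyl-1,3-dioxan-2-yl)-3-methoxyphenyl]-3-[4-(benzyloxy)-3,5-dimethoxyphenyl]-3-hydroxypropanoyl]-1,3-oxazolidin-2-one F2.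
- LiBH4 would give (1S,2R)-2-[2-(benzyloxy)-5-(5,5-dimethyl-1,3-dioxan-2-yl)-3-methoxyphenyl]-1-[4-(benzyloxy)-3,5-dimethoxyphenyl]propane-1,3-diol F3.
- Hydrogenolysis (H2, Pd/C, NaHCO3, EtOAc) would give (1S,2R)-2-[5-(5,5-dimethyl-1,3-dioxan-2-yl)-2-hydroxy-3-methoxyphenyl]-1-(4-hydroxy-3,5-dimethoxyphenyl)propane-1,3-diol F4.
- 1 M HCl in THF would ionise the para-hydroxybenzylic alcohol, let O1 close ring B to the trans isomer and hydrolyse the acetal, which gives 23.

Step 11. Facial selectivity may be incomplete, the acidic α-aryl centre may epimerise under the basic conditions, or the electron-rich benzylic bromide may decompose before it is consumed. The fallback uses catalytic asymmetric hydrogenation instead of auxiliary control. It sets out from acid 10 (with aldehyde 14) and comes back at 19.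
- A Perkin condensation (Ac2O, Et3N, 110 °C, then aqueous hydrolysis of the mixed anhydride) should give (2E)-2-[2-(benzyloxy)-5-(5,5-dimethyl-1,3-dioxan-2-yl)-3-methoxyphenyl]-3-[4-(benzyloxy)-3,5-dimethoxyphenyl]prop-2-enoic acid F5.
- Enantioselective hydrogenation of this α-arylcinnamic acid would give (2R)-2-[2-(benzyloxy)-5-(5,5-dimethyl-1,3-dioxan-2-yl)-3-methoxyphenyl]-3-[4-(benzyloxy)-3,5-dimethoxyphenyl]propanoic acid F6. The catalyst would be [Ir(cod)(L)]B[C6H3(CF3)2]4 with L a chiral spiro phosphine–oxazoline, under H2 with Et3N in MeOH. The ligand enantiomer that delivers the R acid would have to be identified in a trial run.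
- LiAlH4 in THF at 0 °C would reduce F6 to 19.

Step 13. Hydrogenolysis of the benzylic C–O bonds of the acetal may compete with O-debenzylation, or the hindered ring C benzyl ether may be cleaved incompletely. The fallback reverses the order and removes the benzyl groups with a Lewis acid instead of hydrogen. It sets out from 19 and comes back at 21.
- 1 M HCl in THF would hydrolyse the acetal to 4-(benzyloxy)-3-[(2R)-1-[4-(benzyloxy)-3,5-dimethoxyphenyl]-3-hydroxypropan-2-yl]-5-methoxybenzaldehyde F7.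
- BCl3 with pentamethylbenzene as cation scavenger (CH2Cl2, −78 °C) would cleave both aryl benzyl ethers and give 21.

Further compounds
F1 | step 14 | (4S)-4-benzyl-3-{2-[2-(benzyloxy)-5-(5,5-dimethyl-1,3-dioxan-2-yl)-3-methoxyphenyl]acetyl}-1,3-oxazolidin-2-one | O=C(Cc1cc(C2OCC(C)(C)CO2)cc(OC)c1OCc1ccccc1)N1[C@@H](Cc2ccccc2)COC1=O
F2 | step 14 | (4S)-4-benzyl-3-[(2S,3S)-2-[2-(benzyloxy)-5-(5,5-dimethyl-1,3-dioxan-2-yl)-3-methoxyphenyl]-3-[4-(benzyloxy)-3,5-dimethoxyphenyl]-3-hydroxypropanoyl]-1,3-oxazolidin-2-one | O=C([C@@H](c1cc(C2OCC(C)(C)CO2)cc(OC)c1OCc1ccccc1)[C@H](O)c1cc(OC)c(OCc2ccccc2)c(OC)c1)N1[C@@H](Cc2ccccc2)COC1=O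
F3 | step 14 | (1S,2R)-2-[2-(benzyloxy)-5-(5,5-dimethyl-1,3-dioxan-2-yl)-3-methoxyphenyl]-1-[4-(benzyloxy)-3,5-dimethoxyphenyl]propane-1,3-diol | OC[C@@H](c1cc(C2OCC(C)(C)CO2)cc(OC)c1OCc1ccccc1)[C@H](O)c1cc(OC)c(OCc2ccccc2)c(OC)c1
F4 | step 14 | (1S,2R)-2-[5-(5,5-dimethyl-1,3-dioxan-2-yl)-2-hydroxy-3-methoxyphenyl]-1-(4-hydroxy-3,5-dimethoxyphenyl)propane-1,3-diol | OC[C@@H](c1cc(C2OCC(C)(C)CO2)cc(OC)c1O)[C@H](O)c1cc(OC)c(O)c(OC)c1
F5 | step 11 | (2E)-2-[2-(benzyloxy)-5-(5,5-dimethyl-1,3-dioxan-2-yl)-3-methoxyphenyl]-3-[4-(benzyloxy)-3,5-dimethoxyphenyl]prop-2-enoic acid | OC(=O)/C(=C/c1cc(OC)c(OCc2ccccc2)c(OC)c1)c1cc(C2OCC(C)(C)CO2)cc(OC)c1OCc1ccccc1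
F6 | step 11 | (2R)-2-[2-(benzyloxy)-5-(5,5-dimethyl-1,3-dioxan-2-yl)-3-methoxyphenyl]-3-[4-(benzyloxy)-3,5-dimethoxyphenyl]propanoic acid | OC(=O)[C@H](Cc1cc(OC)c(OCc2ccccc2)c(OC)c1)c1cc(C2OCC(C)(C)CO2)cc(OC)c1OCc1ccccc1
F7 | step 13 | 4-(benzyloxy)-3-[(2R)-1-[4-(benzyloxy)-3,5-dimethoxyphenyl]-3-hydroxypropan-2-yl]-5-methoxybenzaldehyde | OC[C@H](Cc1cc(OC)c(OCc2ccccc2)c(OC)c1)c1cc(C=O)cc(OC)c1OCc1ccccc1
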